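## Analysis of the target

The target 16 is a 2,3-dihydrobenzofuran neolignan in which ring A (C3a to C7a) is fused to a dihydrofuran ring (O1, C2, C3); C2 carries a 3,4,5-trimethoxyphenyl ring, C3 a hydroxymethyl group, and C5, para to O1, an (E)-3-hydroxyprop-1-enyl chain. C2 (R) and C3 (S) are the only stereocentres, they are adjacent and their substituents are trans. Neither is next to a carbonyl group, so they cannot be corrected by equilibration once the ring exists. The sensitive parts are the C2–O1 bond (a benzylic aryl ether that can ionise under acid), the cinnamyl-type allylic alcohol (acid, oxidants, hydrogenation) and two free primary alcohols that never need to be told apart. The difficulty is to combine absolute control of the trans-2,3 pair with the 1,2,4-pattern of ring A, where the chain must sit para to the oxygen and meta to C3. The strategy rests on one feature: O1 and C3 are bonded to the neighbouring ring A carbons C7a and C3a, they are separated from each other only by C2, and C3 bears CH2OH. This is the array obtained when a two-carbon aromatic unit is inserted between the hydroxyl oxygen and the internal epoxide carbon of a 2,3-epoxy alcohol, with the epoxide oxygen becoming the hydroxymethyl oxygen, so ring A can be introduced as an aryne while all stereochemistry is carried by a small acyclic epoxy alcohol.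

## Retrosynthetic reasoning

The last operation is the unveiling of the allylic alcohol: 16 is traced to the methyl cinnamate 15 by changing only the oxidation level of the terminal carbon. No skeletal bond is cut. The acid- and oxidation-sensitive cinnamyl alcohol then exists only in the final compound, and the forward step has only to reduce an unsaturated ester in the 1,2-sense next to a free primary alcohol.

In 15 the bond between C5 of ring A and the side chain is cut, giving aryl chloride 13 and methyl acrylate 14. This is the only skeletal bond remote from both stereocentres, and a halogen at C5 is a small substituent that survives strongly basic chemistry. Chlorine is preferred to bromine because it does not undergo halogen–metal exchange with an aryl anion, and it lies meta to the carbanion of the key step, so it cannot be eliminated. The forward Heck reaction must therefore activate a deactivated C–Cl bond, which needs a bulky electron-rich phosphine on palladium.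

The central disconnection cuts O1–C7a and C3–C3a of 13 together. These are the only bonds joining ring A to the stereogenic part. Cutting both leaves ring A as aryne 11 and the rest as epoxy alcohol 4, in which the hydroxyl oxygen is the future O1, the carbinol carbon is C2, the internal epoxide carbon is C3 and the epoxide oxygen is the future hydroxymethyl oxygen. In the forward direction alkoxide 10 must add to 11 at the carbon para to chlorine, and aryl anion 12 must open the epoxide at its internal carbon with inversion. Inversion at C3 turns an erythro epoxy alcohol into a trans ring, so 4 must be the erythro isomer with an (S)-carbinol and an (R)-oxirane carbon. Cutting elsewhere (C2–O1 or C2–C3) would leave a stereocentre to be created during ring closure; here both are in place beforehand. Aryne 11 is released from silyl triflate 9.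

Epoxy alcohol 4 is simplified by removing the epoxide oxygen, giving racemic allylic alcohol 3. The erythro product from the fast-reacting enantiomer in a Sharpless kinetic resolution has the required relative and absolute configuration, so one operation sets both stereocentres. The forward step must stop below half conversion so that 4 comes from one enantiomer of 3 only.

In 3 the bond between the carbinol carbon and the vinyl group is cut, leading to aldehyde 1 and vinyl Grignard reagent 2, both commercial. A racemic addition suffices.

Silyl triflate 9 is traced through lithium phenoxide 8 and aryllithium 7 to silyl ether 6 and then to 2-bromo-4-chlorophenol 5. The C–Si bond is formed by a retro-Brook shift, so the bromine of 5 decides where silicon, and hence the aryne, will be; the chlorine para to oxygen is carried unchanged.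

## Alternatives that were turned down

Alternative 1: Ring A is built from three alkynes by cutting C3a–C7a, C4–C5 and C6–C7. This gives the acyclic diyne A2, in which O1 carries a triethylsilyl-capped alkynyl group and C3 a terminal alkyne, and the enyne silyl ether A3. In the forward direction a cationic rhodium catalyst such as [Rh(cod)2]BF4 with BINAP (monovalent rhodium) would join the three alkynes to the 7-silylated, doubly silyl-protected benzofuran A1, closing the dihydrofuran ring and ring A together.
- For it: the side chain arrives complete, so no cross-coupling is needed; both stereocentres are set beforehand in an open chain; the silyl group gives a steric handle for orienting A3. On ring A regiocontrol this plan is probably stronger than an aryne addition steered by a remote chlorine.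
- Against it: A2 needs an alkynyl ether on a secondary benzylic oxygen, which is laborious to make and prone to fragment to a ketene on warming. Its propargylic centre C3 can epimerise through an allene under basic steps. The conjugated enyne A3 can react through its alkene or oligomerise. After the key step an aryl–silicon bond and two silyl ethers must be removed in the presence of the acid-sensitive C2–O1 bond.
- Comparison: the precursor alone should cost more steps than the whole chosen route, which buys its carbocycle and pays with a two-step side-chain installation.

Alternative 2: Ring A is again made de novo, by cutting C5–C6 and C7–C7a. The dihydrofuran is fused to the 2-pyranone A5, whose ester-bearing carbon becomes C5 and whose alkoxy-substituted ring-fusion carbon becomes C7a; the two missing carbons come from ethyl vinyl ether A6. On heating, cycloaddition across those two carbons, loss of CO2 from the bridged adduct and loss of ethanol would give the aromatic 5-carboxylate A4.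
- For it: the position of the C5 substituent is fixed by the pyranone, so the ring A regiochemistry question does not arise. On this point the alternative is clearly stronger than the chosen route.
- Against it: A5 is a ketene-acetal-type pyranone that must be grown over several steps from a saturated lactone already carrying both stereocentres, so the stereochemical problem is only moved earlier. C3–H in A5 is vinylogously activated, which makes epimerisation or β-elimination of O1 under thermal conditions a real risk. A4 ends in a one-carbon ester, which needs reduction, oxidation, olefination, a second reduction and a desilylation to become the allylic alcohol.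
- Comparison: the chosen strategy reaches the ring system with both stereocentres from a two-step precursor and finishes in two steps, at the price of less certain regiochemistry and an untested key step.

Alternative 3: The C3–C3a bond is traced to the C4–C4a bond of a flavanone. The (R)-6-bromoflavanone A8 would be treated with the trivalent iodine oxidant (diacetoxyiodo)benzene A9 and acid in an orthoformate medium. After α-functionalisation of C3 of the chromanone by A9, ring A migrates from C4 to C3, the six-membered ring contracts, and the former carbonyl carbon emerges as the methyl ester of A7, trans for steric reasons.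
- For it: flavanones are very accessible, the ring contraction is an established reaction type for this skeleton, the bromine is fixed at the right position from the start, and bromide is a better coupling handle than chloride. In precedent and ring A regiochemistry this alternative is stronger.
- Against it: the absolute configuration depends entirely on C2 of A8, which racemises by reversible ring opening to the chalcone under acidic or basic conditions, and an enantioselective flavanone synthesis adds steps. With an electron-rich 2-aryl group, migration of that aryl group (towards isoflavones) and dehydrogenation to the flavone compete with ring A migration, and the oxidant A9 can attack the trimethoxyphenyl ring. A7 still needs an ester reduction as well as the side-chain installation.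
- Comparison: the chosen plan sets both centres by a Sharpless epoxidation and a stereospecific SN2 opening, has no epimerisable centre at any stage, and should be several steps shorter. That is what it offers in exchange for lacking direct precedent.

Key step: step 5

Remark on the chemistry: the target is read as the 2,3-trans (2R,3S) isomer with an E alkene; metal alkoxides that are only protonated during aqueous work-up are not numbered separately.

## Route

Step 1
Reactants: 1 3,4,5-trimethoxybenzaldehyde; 2 vinylmagnesium bromide
Product: 3 rac-1-(3,4,5-trimethoxyphenyl)prop-2-en-1-ol
Conditions: THF, 0 °C; then aq. NH4Cl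
Reagents that add atoms: none
Why: Grignard 1,2-addition to a non-enolisable aryl aldehyde; the alcohol is made racemic on purpose because the next step selects one enantiomer.

Step 2
Reactants: 3 rac-1-(3,4,5-trimethoxyphenyl)prop-2-en-1-ol
Product: 4 (S)-[(R)-oxiran-2-yl](3,4,5-trimethoxyphenyl)methanol (erythro)
Conditions: Ti(OiPr)4 (0.3 equiv), L-(+)-DIPT (0.36 equiv), t-BuOOH (0.45 equiv), 4 Å MS, CH2Cl2, −20 °C
Reagents that add atoms: tert-butyl hydroperoxide, CC(C)(C)OO
Why: Sharpless kinetic resolution: with L-(+)-DIPT the (R)-enantiomer of 3 should be epoxidised much faster than the (S)-enantiomer and with high erythro selectivity, so stopping below half conversion should give 4 and leave (S)-3 behind. The carbinol centre is set by enantiomer selection and the oxirane centre by face-selective oxygen transfer from the titanium tartrate complex.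

Step 3
Reactants: 5 2-bromo-4-chlorophenol
Product: 6 (2-bromo-4-chlorophenoxy)trimethylsilane
Conditions: (Me3Si)2NH, THF, 70 °C; evaporate
Reagents that add atoms: hexamethyldisilazane, C[Si](C)(C)N[Si](C)(C)C
Why: O-silylation of a phenol with hexamethyldisilazane; ammonia is the only by-product, so crude 6 can be used after evaporation.

Step 4
Reactants: 6 (2-bromo-4-chlorophenoxy)trimethylsilane
Product: 9 4-chloro-2-(trimethylsilyl)phenyl trifluoromethanesulfonate, via aryllithium 7 (not isolated), via lithium phenoxide 8 (not isolated)
Conditions: n-BuLi, THF, −100 to −78 °C; then Tf2O, −100 to −78 °C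
Reagents that add atoms: trifluoromethanesulfonic anhydride, O=S(=O)(OS(=O)(=O)C(F)(F)F)C(F)(F)F
Why: Bromine–lithium exchange (far faster than any reaction at the aryl chloride at this temperature) gives 7, whose retro-Brook 1,3-shift of silicon from oxygen to carbon gives 8; O-triflation then gives the standard ortho-silylaryl triflate aryne precursor. The chlorine is meta to lithium in 7, so no aryne can form prematurely.

Step 5
Reactants: 4 (S)-[(R)-oxiran-2-yl](3,4,5-trimethoxyphenyl)methanol; 9 4-chloro-2-(trimethylsilyl)phenyl trifluoromethanesulfonate
Product: 13 trans-(2R,3S)-[5-chloro-2-(3,4,5-trimethoxyphenyl)-2,3-dihydro-1-benzofuran-3-yl]methanol, via potassium alkoxide 10 (not isolated), via 4-chlorobenzyne 11 (not isolated), via aryl anion 12 (not isolated)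
Conditions: 4 (1.5 equiv), KH, THF, 0 °C; then 9 (1.0 equiv), CsF, 18-crown-6, THF, −20 °C to rt; then aq. NH4Cl
Reagents that add atoms: none
Why: Proposed new method: fluoride removes the silyl group of 9 and triflate leaves to give aryne 11; alkoxide 10 adds to the aryne carbon para to chlorine, forming O1–C7a and leaving aryl anion 12 at the carbon meta to chlorine, which attacks the adjacent epoxide carbon anti to its C–O bond and forms C3–C3a; the closest known reaction types are the addition of oxygen nucleophiles to arynes with capture of the aryl anion by a tethered electrophile, and the Parham-type cyclisation of ortho-lithiated aryl glycidyl ethers to 2,3-dihydrobenzofuran-3-ylmethanols. The dihydrofuran ring closes in the 5-exo-tet mode, with the breaking epoxide C–O bond outside the new ring. C3 is set by stereospecific SN2 inversion at the (R)-oxirane carbon made in step 2; C2 keeps its geometry because only its O–H bond reacts (the descriptor changes from S to R through priorities alone), and inversion at C3 of the erythro array gives the 2,3-trans ring, (2R,3S). Regioselectivity on the aryne depends on the inductive effect of chlorine, which stabilises the developing carbanion better at the meta than at the para carbon; this bias should be modest, so some 6-chloro isomer is expected and must be removed by chromatography or crystallisation. 5-exo opening is favoured over 6-endo because the three-atom tether allows backside approach to the internal epoxide carbon but strains approach to the terminal one. Payne rearrangement of 10 is unimolecular and must stay slower than aryne capture, so 10 is formed cold with KH (no amine or alcohol by-product that could protonate 12), acetonitrile and ammonium fluorides are avoided, and 10 is kept in excess over 9 so that the product alkoxide competes less for the aryne.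

Step 6
Reactants: 13 trans-(2R,3S)-[5-chloro-2-(3,4,5-trimethoxyphenyl)-2,3-dihydro-1-benzofuran-3-yl]methanol; 14 methyl acrylate
Product: 15 methyl (E)-3-[(2R,3S)-3-(hydroxymethyl)-2-(3,4,5-trimethoxyphenyl)-2,3-dihydro-1-benzofuran-5-yl]prop-2-enoate
Conditions: Pd2(dba)3 (zerovalent palladium, 2 mol%), P(t-Bu)3 (8 mol%), Cy2NMe, 1,4-dioxane, 110 °C
Reagents that add atoms: none
Why: Heck reaction of an aryl chloride; the electron-rich, bulky tri-tert-butylphosphine on palladium makes oxidative addition into the deactivated para-alkoxy C–Cl bond feasible, and syn insertion followed by β-hydride elimination gives the E-cinnamate. The amine base does not affect the free alcohol or the stereocentres, neither of which has an acidic C–H.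

Step 7
Reactants: 15 methyl (E)-3-[(2R,3S)-3-(hydroxymethyl)-2-(3,4,5-trimethoxyphenyl)-2,3-dihydro-1-benzofuran-5-yl]prop-2-enoate
Product: 16 (E)-3-[(2R,3S)-3-(hydroxymethyl)-2-(3,4,5-trimethoxyphenyl)-2,3-dihydro-1-benzofuran-5-yl]prop-2-en-1-ol
Conditions: i-Bu2AlH (DIBAL-H, 4 equiv), CH2Cl2, −78 to 0 °C; then aq. potassium sodium tartrate
Reagents that add atoms: none
Why: DIBAL-H reduces α,β-unsaturated esters in the 1,2-sense to allylic alcohols with retention of alkene geometry; the extra equivalents allow for the free hydroxyl group, and the neutral tartrate work-up protects the acid-sensitive benzylic ether and cinnamyl alcohol.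

## Compound list

1 | 3,4,5-trimethoxybenzaldehyde | COc1cc(C=O)cc(OC)c1OC | starting material
2 | vinylmagnesium bromide | C=C[Mg]Br | starting material
3 | rac-1-(3,4,5-trimethoxyphenyl)prop-2-en-1-ol | COc1cc(C(O)C=C)cc(OC)c1OC | intermediate
4 | (S)-[(R)-oxiran-2-yl](3,4,5-trimethoxyphenyl)methanol | COc1cc([C@H](O)[C@H]2CO2)cc(OC)c1OC | intermediate
5 | 2-bromo-4-chlorophenol | Oc1ccc(Cl)cc1Br | starting material
6 | (2-bromo-4-chlorophenoxy)trimethylsilane | C[Si](C)(C)Oc1ccc(Cl)cc1Br | intermediate
7 | [5-chloro-2-(trimethylsilyloxy)phenyl]lithium | [Li]c1cc(Cl)ccc1O[Si](C)(C)C | intermediate (not isolated)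
8 | lithium 4-chloro-2-(trimethylsilyl)phenoxide | [Li+].[O-]c1ccc(Cl)cc1[Si](C)(C)C | intermediate (not isolated)
9 | 4-chloro-2-(trimethylsilyl)phenyl trifluoromethanesulfonate | C[Si](C)(C)c1cc(Cl)ccc1OS(=O)(=O)C(F)(F)F | intermediate
10 | potassium (S)-[(R)-oxiran-2-yl](3,4,5-trimethoxyphenyl)methanolate | COc1cc([C@H]([O-])[C@H]2CO2)cc(OC)c1OC.[K+] | intermediate (not isolated)
11 | 4-chlorobenzyne (4-chloro-1,2-didehydrobenzene) | ClC1=CC#CC=C1 | intermediate (not isolated)
12 | {5-chloro-2-[(S)-[(R)-oxiran-2-yl](3,4,5-trimethoxyphenyl)methoxy]phenyl}potassium | COc1cc([C@H](Oc2ccc(Cl)cc2[K])[C@H]3CO3)cc(OC)c1OC | intermediate (not isolated)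
13 | trans-(2R,3S)-[5-chloro-2-(3,4,5-trimethoxyphenyl)-2,3-dihydro-1-benzofuran-3-yl]methanol | COc1cc([C@@H]2Oc3ccc(Cl)cc3[C@H]2CO)cc(OC)c1OC | intermediate
14 | methyl acrylate | C=CC(=O)OC | starting material
15 | methyl (E)-3-[(2R,3S)-3-(hydroxymethyl)-2-(3,4,5-trimethoxyphenyl)-2,3-dihydro-1-benzofuran-5-yl]prop-2-enoate | COc1cc([C@@H]2Oc3ccc(/C=C/C(=O)OC)cc3[C@H]2CO)cc(OC)c1OC | intermediate
16 | (E)-3-[(2R,3S)-3-(hydroxymethyl)-2-(3,4,5-trimethoxyphenyl)-2,3-dihydro-1-benzofuran-5-yl]prop-2-en-1-ol | COc1cc([C@@H]2Oc3ccc(/C=C/CO)cc3[C@H]2CO)cc(OC)c1OC | target

## Step count and least certain steps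

Total: 7 steps. Longest linear sequence: 5 steps (steps 1, 2, 5, 6, 7; the branch through steps 3 and 4 is equally long).

**Step 5 (key step).** The following processes are the most likely to cause failure:
- Payne rearrangement of the epoxy alkoxide before it meets the aryne. It is intramolecular, favoured thermodynamically (internal epoxide, primary alkoxide) and accelerated by the crown-ether-separated cation; it would divert material to a constitutional isomer.
- Unselective addition to the two aryne carbons, because the chlorine is remote.
- Protonation of the aryl anion before ring closure.
- Arylation of the product alkoxide by a second aryne.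

Fallback (known chemistry, from 4, returning at 13): the two bonds are made one after the other. The sodium alkoxide of 4 (NaH, toluene, 0 °C to rt; sodium chelated between the two oxygens disfavours the anti arrangement needed for Payne rearrangement) is O-arylated without a metal catalyst by (2-bromo-4-chlorophenyl)(2,4,6-trimethoxyphenyl)iodonium 4-methylbenzenesulfonate F1. F1 is prepared in one pot from commercial 2-bromo-4-chloro-1-iodobenzene, mCPBA, TsOH and 1,3,5-trimethoxybenzene, and its trimethoxyphenyl group acts as the non-transferred ligand. The product is the aryl ether (R)-2-[(S)-(2-bromo-4-chlorophenoxy)(3,4,5-trimethoxyphenyl)methyl]oxirane F2, formed with retention at the carbinol carbon. Bromine–lithium exchange on F2 (n-BuLi, THF, −78 °C, chloride inert) and warming then effect the Parham-type 5-exo cyclisation of the aryllithium onto the epoxide, with inversion, to give 13. The bromine position fixes the ring A regiochemistry, so no isomer separation is needed.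

**Step 2.** Epoxidation of a monosubstituted alkene is slow under titanium tartrate catalysis, so conversion may stall; forcing it would erode the enantiomeric purity of the product, which in a kinetic resolution falls as conversion approaches one half. Lewis-acid-promoted opening of the benzylic epoxy alcohol during the long reaction time is a second risk.

Fallback (from 3, returning at 4): enantiomer separation and epoxidation are decoupled. Lipase-catalysed acylation of 3 (Novozym 435, vinyl acetate, MTBE, rt) should acylate the (R)-enantiomer selectively, giving (R)-1-(3,4,5-trimethoxyphenyl)prop-2-en-1-yl acetate F3, which is separated from the unreacted (S)-alcohol. Methanolysis (K2CO3, MeOH, 0 °C) gives (R)-1-(3,4,5-trimethoxyphenyl)prop-2-en-1-ol F4. F4 is then epoxidised to full conversion in the matched sense (Ti(OiPr)4, L-(+)-DIPT, t-BuOOH, 4 Å MS, CH2Cl2, −20 °C) to give 4. The epoxidation now needs only diastereoselectivity and no conversion control.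

**Step 6.** Oxidative addition into the electron-rich aryl chloride may be sluggish, and at the temperature required the catalyst may deactivate or the acrylate may polymerise.

Fallback (from 13, returning at 16, bypassing 15): Suzuki–Miyaura coupling of 13 with the commercial alkenylboronate (E)-tert-butyldimethyl{[3-(4,4,5,5-tetramethyl-1,3,2-dioxaborolan-2-yl)prop-2-en-1-yl]oxy}silane (Pd(OAc)2, SPhos, K3PO4, toluene–water, 90 °C), which is reliable for aryl chlorides. This gives [(2R,3S)-5-[(E)-3-(tert-butyldimethylsilyloxy)prop-1-en-1-yl]-2-(3,4,5-trimethoxyphenyl)-2,3-dihydro-1-benzofuran-3-yl]methanol F5. Desilylation of F5 (Bu4NF, THF, 0 °C) gives 16 directly and makes the ester reduction unnecessary.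

## Further compounds

F1 | step 5 | (2-bromo-4-chlorophenyl)(2,4,6-trimethoxyphenyl)iodonium 4-methylbenzenesulfonate | COc1cc(OC)c([I+]c2ccc(Cl)cc2Br)c(OC)c1.Cc1ccc(cc1)S(=O)(=O)[O-]
F2 | step 5 | (R)-2-[(S)-(2-bromo-4-chlorophenoxy)(3,4,5-trimethoxyphenyl)methyl]oxirane | COc1cc([C@H](Oc2ccc(Cl)cc2Br)[C@H]3CO3)cc(OC)c1OC
F3 | step 2 | (R)-1-(3,4,5-trimethoxyphenyl)prop-2-en-1-yl acetate | COc1cc([C@H](OC(C)=O)C=C)cc(OC)c1OC
F4 | step 2 | (R)-1-(3,4,5-trimethoxyphenyl)prop-2-en-1-ol | COc1cc([C@H](O)C=C)cc(OC)c1OC
F5 | step 6 | [(2R,3S)-5-[(E)-3-(tert-butyldimethylsilyloxy)prop-1-en-1-yl]-2-(3,4,5-trimethoxyphenyl)-2,3-dihydro-1-benzofuran-3-yl]methanol | COc1cc([C@@H]2Oc3ccc(/C=C/CO[Si](C)(C)C(C)(C)C)cc3[C@H]2CO)cc(OC)c1OC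
A1 | alternative 1 | tert-butyl{[(2R,3S)-5-[(E)-3-(tert-butyldimethylsilyloxy)prop-1-en-1-yl]-7-(triethylsilyl)-2-(3,4,5-trimethoxyphenyl)-2,3-dihydro-1-benzofuran-3-yl]methoxy}dimethylsilane | COc1cc([C@@H]2Oc3c([Si](CC)(CC)CC)cc(/C=C/CO[Si](C)(C)C(C)(C)C)cc3[C@H]2CO[Si](C)(C)C(C)(C)C)cc(OC)c1OC
A2 | alternative 1 | tert-butyldimethyl{[(2S)-2-{(R)-(3,4,5-trimethoxyphenyl)[(triethylsilylethynyl)oxy]methyl}but-3-yn-1-yl]oxy}silane | COc1cc([C@H](OC#C[Si](CC)(CC)CC)[C@H](CO[Si](C)(C)C(C)(C)C)C#C)cc(OC)c1OC
A3 | alternative 1 | tert-butyldimethyl[(E)-pent-2-en-4-yn-1-yloxy]silane | C#C/C=C/CO[Si](C)(C)C(C)(C)C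
A4 | alternative 2 | methyl (2R,3S)-3-[(tert-butyldimethylsilyloxy)methyl]-2-(3,4,5-trimethoxyphenyl)-2,3-dihydro-1-benzofuran-5-carboxylate | COc1cc([C@@H]2Oc3ccc(C(=O)OC)cc3[C@H]2CO[Si](C)(C)C(C)(C)C)cc(OC)c1OC
A5 | alternative 2 | methyl (2R,3S)-3-[(tert-butyldimethylsilyloxy)methyl]-6-oxo-2-(3,4,5-trimethoxyphenyl)-2,3-dihydro-6H-furo[2,3-b]pyran-5-carboxylate | COc1cc([C@@H]2OC3=C(C=C(C(=O)OC)C(=O)O3)[C@H]2CO[Si](C)(C)C(C)(C)C)cc(OC)c1OC
A6 | alternative 2 | ethyl vinyl ether | C=COCC
A7 | alternative 3 | methyl (2R,3R)-5-bromo-2-(3,4,5-trimethoxyphenyl)-2,3-dihydro-1-benzofuran-3-carboxylate (2,3-trans) | COc1cc([C@@H]2Oc3ccc(Br)cc3[C@H]2C(=O)OC)cc(OC)c1OC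
A8 | alternative 3 | (R)-6-bromo-2-(3,4,5-trimethoxyphenyl)chroman-4-one | COc1cc([C@@H]2Oc3ccc(Br)cc3C(=O)C2)cc(OC)c1OC
A9 | alternative 3 | (diacetoxyiodo)benzene | CC(=O)OI(OC(C)=O)c1ccccc1
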